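Its constants are invented.

A flask cannot hold more [D] + [Z] than the smaller of its charges of Q and E, because each step that makes D spends one Q and one E, and the exchange of D with Z merely moves material between the two.

    D ⇌ Z (K1 = 2.1, k1 = 0.00464 min⁻¹)
    Q + E → D + J (k2 = 2.34 × 10⁻⁴ M⁻¹ min⁻¹)
    Q + E + J → D + 2 J (k3 = 0.0141 M⁻² min⁻¹)

the same everywhere: E 1.30 M; time 10 h
- larch: Q 0.60 M
- birch: Q 1.0 M
- alder: Q 1.5 M
- oak: Q 2.5 M
- elm: Q 3.0 M

1. [D] at the end for larch, birch, alder, oak, elm, in this order
2. how that number moves from the first to the last of them (falls all the way / rises, then falls / hardly changes / rises all the way / falls, then rises)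

- "hardly changes" means that all values lie within two and a half points (for a concentration: within two and a half percent of the largest)
- run time (larch): 10 h

Minutes of the meeting on the row.

I opened by freezing what stops moving. In elm the charge of E, 1.30 M, is smaller than the charge of Q, 3.0 M, so E is the limiting reagent, and at that ceiling the sum [D] + [Z] stands still while its split goes on moving. I proposed to carry one number: the relaxed share, the part of [D] + [Z] that is D at equilibrium of the exchange, the inverse of one plus 2.1, which is 32.3 %.

The exchange relaxes, both ways together, with a half-life of 1.69 h, short against the 10 h of the run. So I committed to 0.419 M for elm and 0.419 M for oak. I stopped there. For larch, birch and alder I did not integrate the build-up of J.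

The author of the forecast put the row at 0.248 M, 0.394 M, 0.488 M, 0.453 M and 0.447 M, with the shape "rises, then falls", arguing that “the richest runs finish early enough for D to relax almost to its equilibrium share”. His elm figure stood above mine.

The flasks gave 0.249 M, 0.392 M, 0.485 M, 0.453 M and 0.447 M: rises, then falls, with the turn read near 1.6 M.

The comparison that counts is the relaxation half-life of D and Z, 1.69 h in larch and the same 1.69 h in elm, where k1 and K1 are the same, against the 10 h of the run: elm held [D] at 0.636 M after 5.00 h, with E down to 0.0710 % of its charge, and the excess over 0.419 M, decaying with that half-life for the remaining 5.00 h, leaves 0.447 M, where the run shows 0.447 M. In oak, followed to 100 h, the relaxed share of the 1.30 M ceiling gives 0.419 M, and [D] stood at 0.419 M.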